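Amounts come first: the reagent, at 0.900 equiv, is the limiting reagent against the starting material, and whatever sits in the idle adduct counts as reacted.

| setting | Wednesday's | Tuesday's |
|---|---|---|
| starting material | 0.80 M | 0.80 M |
| reagent | 0.900 equiv | 0.900 equiv |
| scavenger | 0.500 equiv | 1.00 equiv |
| time | 2.0 h | 2.0 h |

    starting material + reagent → intermediate + released group (k1 = 0.015 M⁻¹ s⁻¹)
    starting material + released group ⇌ idle adduct, settled at all times (K2 = 35 M⁻¹)
    intermediate ⇌ isomer of the product (K3 = 2.5, k3 = 7.2 × 10⁻⁵ s⁻¹)
    scavenger + released group → scavenged by-product (k4 = 0.0020 M⁻¹ s⁻¹)
    intermediate ⇌ target (K5 = 0.69, k5 = 6.5 × 10⁻⁴ s⁻¹)

- released group is meant together with its idle adduct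
- what has gone from starting material into another species counts as reacted, even if it can come back
- run time (Wednesday's): 2.0 h

* part of the starting material that has reacted at the end, Wednesday's
* part of the starting material that has reacted at the end, Tuesday's
* what raising the equivalents of scavenger from its lowest to its highest value here does to the part of the starting material that has reacted (changes below 5 percentage points count as none) (it rises / it falls / no change)

My reckoning is a balance in concentrations:

| | Wednesday's | Tuesday's |
|---|---|---|
| released group the reagent can free | 0.720 M | 0.720 M |
| scavenger charged | 0.400 M | 0.800 M |
| starting material beyond the reagent | 0.0800 M | 0.0800 M |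
| released group left after these | 0.240 M | −0.160 M |

The first row counts as reached, since starting material has a half-life of 1.1 min by step 1, far shorter than the run of 2.0 h. The second row is taken as consumed on Wednesday's: I reckon that scavenger, at a c(released group) of 0.240 M, has a half-life of 0.401 h by step 4, shorter than the run. The third row divides between free starting material and idle adduct.

The last row gives that division. With c(released group) at 0.240 M, one over (one plus 35 M⁻¹ times c(released group)) gives 10.6%. This is the free share: the part of the starting material beyond the reagent that stands unbound. Wednesday's reacted part is therefore 98.9%.

Tuesday's last row is negative, so that balance does not carry over: idle adduct gives released group back as scavenger takes it. The scavenger charged exceeds the released group by 0.0800 M. Integrating step 4 from 0.720 M of released group, counted as free, leaves 0.0318 M at the end, idle adduct included. Shared with the 0.0800 M of starting material beyond the reagent through 35 M⁻¹, that gives a free c(released group) of 0.0104 M. The free share is then 73.3%, and the reacted part 92.7%. My fall of 6.3 percentage points exceeds the 5 points that counts, so I say it falls.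

The forecast says 98.4%, 95% and no change. It differs from mine on the trend: doubling the scavenger “lowers the reacted part by only about 3 to 4 points”.

The simulation gives 98.3% and 95.9%, a change of −2.4 points, which is no change. Tuesday's free released group reads 0.0498 M at 2.00 h, more than my 0.0104 M. The neighbouring flask is Wednesday's with 0.540 equiv of reagent, and its reagent is down to 0%. So 46.0% of the starting material lies beyond the reagent. Its released group reads 0.0314 M, which makes the free share 47.7%, against 10.6% reckoned for Wednesday's. The reacted part comes to 78.1%, and the simulation of that flask gives 78.1%.

The constants were set for the occasion, and the outcome is calculated.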